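**Strategy.** The target is read as a bicyclo[2.2.2]octan-2-one (ring A carbons C1–C5 and C10, bridged by C20–C9) fused to cyclohexane ring B. Its C3–C20 and C9–C10 bonds are disconnected together by a retro-Diels–Alder step. In the forward sense, a thermal intramolecular Diels–Alder reaction joins the 2-silyloxy-1,3-diene C3=C2(OSi)–C1=C10 of a cyclohexadiene to the 1,1-disubstituted alkene C9=C20, tethered through C6–C7–C8 to quaternary C5. One operation closes ring B and the bicycle, sets C3, C9 and C10, and leaves the C2 ketone masked as a silyl enol ether. The precursor is a monocyclic 4,4,5-trisubstituted cyclohex-2-enone carrying the complete, stereodefined acyclic chain.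

Key step: step 13

Remark (numbering used throughout, clerodane-type): ring A = C1, C2 (ketone), C3, C4 (methyl C18), C5 (methyl C19), C10; ring B = C5, C6 (OAc), C7, C8 (methyl C17), C9, C10; C20 = CH2 linking C9 and C3; side chain C11–C12–C13(methyl C16)(OH)–C14=C15.

Assumption: (S)-(+)-linalool (coriandrol) is taken as a commercial chiral-pool material of adequate enantiomeric purity.

Remark (sense of induction): the catalyst enantiomers in steps 2, 9 and 10 are assigned from the accepted models for these catalyst classes, not from a result on this substrate.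

**Step 1**
Reactants: 1 but-3-en-2-one (methyl vinyl ketone)
Product: 2 2-(triisopropylsilyloxy)buta-1,3-diene
Conditions: TIPSOTf, Et3N, Et2O, 0 °C → rt
Reagents that add atoms: triisopropylsilyl trifluoromethanesulfonate (CC(C)[Si](C(C)C)(C(C)C)OS(=O)(=O)C(F)(F)F)
Why: Soft enolisation and O-silylation of the methyl ketone (silyl enol ether formation) should give the 2-silyloxydiene, the bulky silyl group making the later enol ether robust through steps 2–11.

**Step 2**
Reactants: 2 2-(triisopropylsilyloxy)buta-1,3-diene; 3 (E)-2-methylbut-2-enal (tiglic aldehyde)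
Product: 4 (1R,6R)-1,6-dimethyl-4-(triisopropylsilyloxy)cyclohex-3-ene-1-carbaldehyde
Conditions: (S)-B-(o-tolyl)-diphenylprolinol oxazaborolidine (20 mol%), Tf2NH (20 mol%), CH2Cl2, −78 → −20 °C
Reagents that add atoms: none
Why: Oxazaborolidinium-catalysed enantioselective Diels–Alder reaction in which the boron-bound s-trans enal (formyl C–H···O contact) is attacked on the face remote from the shielding phenyl group, which should set quaternary C5 and C4 in absolute terms, while the (E)-geometry of 3 makes the two methyl groups cis and the 2-silyloxy group directs the "para" regiochemistry.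

**Step 3**
Reactants: 4 (1R,6R)-1,6-dimethyl-4-(triisopropylsilyloxy)cyclohex-3-ene-1-carbaldehyde; 5 (E)-1-bromoprop-1-ene
Product: 7 (E)-1-[(1R,6R)-1,6-dimethyl-4-(triisopropylsilyloxy)cyclohex-3-en-1-yl]but-2-en-1-ol (both C6 epimers), via (E)-prop-1-enyllithium 6 (not isolated)
Conditions: 5, t-BuLi (2 equiv), Et2O, −78 °C; then 4, −78 → −20 °C; aq NH4Cl
Reagents that add atoms: none
Why: Bromine–lithium exchange with retention of alkene geometry and 1,2-addition of the alkenyllithium to the non-enolisable aldehyde; the C6 carbinol configuration is irrelevant because it is oxidised in step 4.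

**Step 4**
Reactants: 7 (E)-1-[(1R,6R)-1,6-dimethyl-4-(triisopropylsilyloxy)cyclohex-3-en-1-yl]but-2-en-1-ol
Product: 8 (E)-1-[(1R,6R)-1,6-dimethyl-4-(triisopropylsilyloxy)cyclohex-3-en-1-yl]but-2-en-1-one
Conditions: MnO2 (excess), CH2Cl2, rt
Reagents that add atoms: none
Why: Allylic alcohol oxidation with MnO2 should give the (E)-enone without touching the silyl enol ether or isomerising the alkene.

**Step 5**
Reactants: 9 (S)-(+)-linalool, (3S)-3,7-dimethylocta-1,6-dien-3-ol
Product: 10 triethyl{[(3S)-3,7-dimethylocta-1,6-dien-3-yl]oxy}silane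
Conditions: TESOTf, 2,6-lutidine, CH2Cl2, −78 → 0 °C
Reagents that add atoms: triethylsilyl trifluoromethanesulfonate (CC[Si](CC)(CC)OS(=O)(=O)C(F)(F)F)
Why: Silylation of the tertiary alcohol with the silyl triflate; C13 (S) comes from the chiral pool and is not touched again.

**Step 6**
Reactants: 10 triethyl{[(3S)-3,7-dimethylocta-1,6-dien-3-yl]oxy}silane
Product: 11 (4S)-4-methyl-4-(triethylsilyloxy)hex-5-enal
Conditions: O3, CH2Cl2, pyridine (cat.), −78 °C, Sudan Red 7B end point; then PPh3, −78 °C → rt
Reagents that add atoms: ozone ([O-][O+]=O)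
Why: Indicator-controlled ozonolysis should cleave the electron-rich trisubstituted alkene in preference to the monosubstituted vinyl group, and reductive work-up gives the aldehyde (future C9).

**Step 7**
Reactants: 11 (4S)-4-methyl-4-(triethylsilyloxy)hex-5-enal
Product: 12 (3S)-3-methyl-3-(triethylsilyloxy)hept-1-en-6-yne
Conditions: dimethyl (1-diazo-2-oxopropyl)phosphonate, K2CO3, MeOH, 0 °C → rt
Reagents that add atoms: dimethyl (1-diazo-2-oxopropyl)phosphonate (COP(=O)(OC)C(=[N+]=[N-])C(C)=O)
Why: Seyferth–Gilbert homologation with the Ohira–Bestmann reagent converts the aldehyde into the terminal alkyne (adding C20) under mild base, the aldehyde having no α-stereocentre.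

**Step 8**
Reactants: 12 (3S)-3-methyl-3-(triethylsilyloxy)hept-1-en-6-yne
Product: 14 2-[(5S)-5-methyl-5-(triethylsilyloxy)hepta-1,6-dien-2-yl]-4,4,5,5-tetramethyl-1,3,2-dioxaborolane, via alkenylalane 13 (not isolated)
Conditions: NiCl2(dppp) (3 mol%), i-Bu2AlH (1.3 equiv), THF, 0 °C → rt; then MeOBpin, 0 → 60 °C
Reagents that add atoms: 2-methoxy-4,4,5,5-tetramethyl-1,3,2-dioxaborolane (COB1OC(C)(C)C(C)(C)O1)
Why: Nickel-catalysed α-selective (Markovnikov) hydroalumination of the terminal alkyne places aluminium on the internal carbon (future C9), and aluminium-to-boron exchange with the methoxyboronate should give the 1,1-disubstituted alkenylboronate.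

**Step 9**
Reactants: 8 (E)-1-[(1R,6R)-1,6-dimethyl-4-(triisopropylsilyloxy)cyclohex-3-en-1-yl]but-2-en-1-one; 14 2-[(5S)-5-methyl-5-(triethylsilyloxy)hepta-1,6-dien-2-yl]-4,4,5,5-tetramethyl-1,3,2-dioxaborolane
Product: 15 (3R,7S)-1-[(1R,6R)-1,6-dimethyl-4-(triisopropylsilyloxy)cyclohex-3-en-1-yl]-3,7-dimethyl-4-methylidene-7-(triethylsilyloxy)non-8-en-1-one
Conditions: [Rh(OH)(cod)]2 (2.5 mol%), (S)-BINAP (6 mol%), KOH (0.5 equiv), 1,4-dioxane/H2O (10:1), 40 °C
Reagents that add atoms: none
Why: Rhodium-catalysed asymmetric conjugate addition (Hayashi–Miyaura reaction) to the only enone present, the ring ketone being masked, in which (S)-BINAP is chosen by analogy with linear (E)-enones to deliver the alkenyl group to the Re face of C8 (Si face of C7) and so set C8 as R under catalyst control.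

**Step 10**
Reactants: 15 (3R,7S)-1-[(1R,6R)-1,6-dimethyl-4-(triisopropylsilyloxy)cyclohex-3-en-1-yl]-3,7-dimethyl-4-methylidene-7-(triethylsilyloxy)non-8-en-1-one
Product: 16 (1R,3R,7S)-1-[(1R,6R)-1,6-dimethyl-4-(triisopropylsilyloxy)cyclohex-3-en-1-yl]-3,7-dimethyl-4-methylidene-7-(triethylsilyloxy)non-8-en-1-ol
Conditions: (S)-2-methyl-CBS-oxazaborolidine (1 equiv), catecholborane, toluene, −78 → −30 °C; aq NaOH wash
Reagents that add atoms: none
Why: Corey–Bakshi–Shibata reduction in which the quaternary C5 side acts as the large group and C7H2 as the small one, so the (S)-catalyst should give the (6R)-alcohol under reagent control, while catecholborane leaves the three C=C bonds alone at this temperature.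

**Step 11**
Reactants: 16 (1R,3R,7S)-1-[(1R,6R)-1,6-dimethyl-4-(triisopropylsilyloxy)cyclohex-3-en-1-yl]-3,7-dimethyl-4-methylidene-7-(triethylsilyloxy)non-8-en-1-ol
Product: 17 (1R,3R,7S)-1-[(1R,6R)-1,6-dimethyl-4-(triisopropylsilyloxy)cyclohex-3-en-1-yl]-3,7-dimethyl-4-methylidene-7-(triethylsilyloxy)non-8-en-1-yl acetate
Conditions: Ac2O, Et3N, DMAP, CH2Cl2, rt
Reagents that add atoms: acetic anhydride (CC(=O)OC(C)=O)
Why: DMAP-catalysed acylation of the hindered secondary alcohol; the tertiary alcohol is already silylated, so no competing acetylation can occur.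

**Step 12**
Reactants: 17 (1R,3R,7S)-1-[(1R,6R)-1,6-dimethyl-4-(triisopropylsilyloxy)cyclohex-3-en-1-yl]-3,7-dimethyl-4-methylidene-7-(triethylsilyloxy)non-8-en-1-yl acetate
Product: 18 (1R,3R,7S)-1-[(1S,6R)-1,6-dimethyl-4-oxocyclohex-2-en-1-yl]-3,7-dimethyl-4-methylidene-7-(triethylsilyloxy)non-8-en-1-yl acetate
Conditions: Pd(OAc)2 (1.2 equiv), MeCN, 40 °C
Reagents that add atoms: none
Why: Saegusa–Ito oxidation, in which palladation of the silyl enol ether at C1 and β-hydride elimination from C10 should give the C1=C10 enone regiospecifically, the enol ether position having been fixed by the cycloaddition of step 2.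

**Step 13**
Reactants: 18 (1R,3R,7S)-1-[(1S,6R)-1,6-dimethyl-4-oxocyclohex-2-en-1-yl]-3,7-dimethyl-4-methylidene-7-(triethylsilyloxy)non-8-en-1-yl acetate
Product: 20 tricyclic cycloadduct (C1=C2 tert-butyldimethylsilyl enol ether and C13 triethylsilyl ether of the target; 3R,4R,5S,6R,8R,9S,10S,13S), via silyl dienol ether 19 (not isolated)
Conditions: TBSOTf, Et3N, toluene, 0 °C → rt; toluene phase decanted from Et3NH·OTf; BHT, 190 °C, sealed tube
Reagents that add atoms: tert-butyldimethylsilyl trifluoromethanesulfonate (CC(C)(C)[Si](C)(C)OS(=O)(=O)C(F)(F)F)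
Why: Soft enolisation can occur only at C3 because C5 is quaternary, giving the cross-conjugated 2-silyloxy-1,3-diene 19, whose C3=C2–C1=C10 unit then undergoes a concerted, thermally allowed suprafacial [4+2] cycloaddition with the tethered C9=C20 alkene. The closest known reaction type is the thermal intramolecular Diels–Alder reaction of 5-alkenyl-2-silyloxycyclohexa-1,3-dienes with unactivated alkenes, a standard entry to bicyclo[2.2.2]octanones. The C3–C20 bond closes the bicyclo[2.2.2]octene (new six-membered ring C3–C20–C9–C10–C1–C2) and the C9–C10 bond closes ring B (C5–C6–C7–C8–C9–C10), both as six-membered closures within one cycloaddition spanned by the three-atom tether C6–C7–C8. C3 and C10 are set because the tether on C5 can deliver the alkene only to the diene face syn to C6 (anti to the C4 methyl), and C9 is set because C8 must sit on the C5 side of the new bridge, which turns C11 toward the silyl enol ether bridge. Regiochemistry (C20 to C3, C9 to C10) is enforced by tether length, the C14=C15 vinyl group cannot reach the diene, and quaternary C5 blocks aromatisation. The step needs only enough thermal driving force to overcome an unactivated 1,1-disubstituted dienophile forming quaternary C9, which intramolecularity should supply.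

**Step 14**
Reactants: 20 tricyclic cycloadduct (C1=C2 tert-butyldimethylsilyl enol ether and C13 triethylsilyl ether of the target)
Product: 21 target CNP0281208.1
Conditions: HF·pyridine, pyridine, THF, 0 °C → rt
Reagents that add atoms: none
Why: Fluoride-mediated desilylation unveils the C2 ketone by protonation at C1 (no stereocentre formed) and frees the C13 alcohol under buffered, non-ionising conditions that should spare the acetate and the tertiary allylic alcohol.

**Compound list**

1 | but-3-en-2-one (methyl vinyl ketone) | CC(=O)C=C | starting material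
2 | 2-(triisopropylsilyloxy)buta-1,3-diene | C=CC(=C)O[Si](C(C)C)(C(C)C)C(C)C | intermediate
3 | (E)-2-methylbut-2-enal (tiglic aldehyde) | C/C=C(\C)C=O | starting material
4 | (1R,6R)-1,6-dimethyl-4-(triisopropylsilyloxy)cyclohex-3-ene-1-carbaldehyde (methyl groups cis) | O=C[C@]1(C)CC=C(O[Si](C(C)C)(C(C)C)C(C)C)C[C@H]1C | intermediate
5 | (E)-1-bromoprop-1-ene | C/C=C/Br | starting material
6 | (E)-prop-1-enyllithium | C/C=C/[Li] | intermediate
7 | (E)-1-[(1R,6R)-1,6-dimethyl-4-(triisopropylsilyloxy)cyclohex-3-en-1-yl]but-2-en-1-ol (both C6 epimers) | C/C=C/C(O)[C@]1(C)CC=C(O[Si](C(C)C)(C(C)C)C(C)C)C[C@H]1C | intermediate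
8 | (E)-1-[(1R,6R)-1,6-dimethyl-4-(triisopropylsilyloxy)cyclohex-3-en-1-yl]but-2-en-1-one | C/C=C/C(=O)[C@]1(C)CC=C(O[Si](C(C)C)(C(C)C)C(C)C)C[C@H]1C | intermediate
9 | (S)-(+)-linalool, (3S)-3,7-dimethylocta-1,6-dien-3-ol | C=C[C@@](C)(O)CCC=C(C)C | starting material
10 | triethyl{[(3S)-3,7-dimethylocta-1,6-dien-3-yl]oxy}silane | C=C[C@@](C)(O[Si](CC)(CC)CC)CCC=C(C)C | intermediate
11 | (4S)-4-methyl-4-(triethylsilyloxy)hex-5-enal | C=C[C@@](C)(O[Si](CC)(CC)CC)CCC=O | intermediate
12 | (3S)-3-methyl-3-(triethylsilyloxy)hept-1-en-6-yne | C=C[C@@](C)(O[Si](CC)(CC)CC)CCC#C | intermediate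
13 | diisobutyl[(5S)-5-methyl-5-(triethylsilyloxy)hepta-1,6-dien-2-yl]aluminium | C=C[C@@](C)(O[Si](CC)(CC)CC)CCC(=C)[Al](CC(C)C)CC(C)C | intermediate
14 | 2-[(5S)-5-methyl-5-(triethylsilyloxy)hepta-1,6-dien-2-yl]-4,4,5,5-tetramethyl-1,3,2-dioxaborolane | C=C[C@@](C)(O[Si](CC)(CC)CC)CCC(=C)B1OC(C)(C)C(C)(C)O1 | intermediate
15 | (3R,7S)-1-[(1R,6R)-1,6-dimethyl-4-(triisopropylsilyloxy)cyclohex-3-en-1-yl]-3,7-dimethyl-4-methylidene-7-(triethylsilyloxy)non-8-en-1-one | C=C[C@@](C)(O[Si](CC)(CC)CC)CCC(=C)[C@H](C)CC(=O)[C@]1(C)CC=C(O[Si](C(C)C)(C(C)C)C(C)C)C[C@H]1C | intermediate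
16 | (1R,3R,7S)-1-[(1R,6R)-1,6-dimethyl-4-(triisopropylsilyloxy)cyclohex-3-en-1-yl]-3,7-dimethyl-4-methylidene-7-(triethylsilyloxy)non-8-en-1-ol | C=C[C@@](C)(O[Si](CC)(CC)CC)CCC(=C)[C@H](C)C[C@@H](O)[C@]1(C)CC=C(O[Si](C(C)C)(C(C)C)C(C)C)C[C@H]1C | intermediate
17 | (1R,3R,7S)-1-[(1R,6R)-1,6-dimethyl-4-(triisopropylsilyloxy)cyclohex-3-en-1-yl]-3,7-dimethyl-4-methylidene-7-(triethylsilyloxy)non-8-en-1-yl acetate | C=C[C@@](C)(O[Si](CC)(CC)CC)CCC(=C)[C@H](C)C[C@@H](OC(C)=O)[C@]1(C)CC=C(O[Si](C(C)C)(C(C)C)C(C)C)C[C@H]1C | intermediate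
18 | (1R,3R,7S)-1-[(1S,6R)-1,6-dimethyl-4-oxocyclohex-2-en-1-yl]-3,7-dimethyl-4-methylidene-7-(triethylsilyloxy)non-8-en-1-yl acetate | C=C[C@@](C)(O[Si](CC)(CC)CC)CCC(=C)[C@H](C)C[C@@H](OC(C)=O)[C@]1(C)C=CC(=O)C[C@H]1C | intermediate
19 | (1R,3R,7S)-1-[(1R,6R)-4-(tert-butyldimethylsilyloxy)-1,6-dimethylcyclohexa-2,4-dien-1-yl]-3,7-dimethyl-4-methylidene-7-(triethylsilyloxy)non-8-en-1-yl acetate | C=C[C@@](C)(O[Si](CC)(CC)CC)CCC(=C)[C@H](C)C[C@@H](OC(C)=O)[C@]1(C)C=CC(O[Si](C)(C)C(C)(C)C)=C[C@H]1C | intermediate
20 | tricyclic cycloadduct: C1=C2 tert-butyldimethylsilyl enol ether and C13 triethylsilyl ether of the target (3R,4R,5S,6R,8R,9S,10S,13S) | C=C[C@@](C)(O[Si](CC)(CC)CC)CC[C@@]12C[C@H]3C(O[Si](C)(C)C(C)(C)C)=C[C@@H]1[C@](C)([C@@H]3C)[C@H](OC(C)=O)C[C@H]2C | intermediate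
21 | CNP0281208.1: (3R,4R,5S,6R,8R,9S,10S,13S)-6-acetoxy-13-hydroxy-3,20-cycloclerod-14-en-2-one (descriptive name, numbering as in the remark) | C=C[C@@](C)(O)CC[C@@]12C[C@H]3C(=O)C[C@@H]1[C@](C)([C@@H]3C)[C@H](OC(C)=O)C[C@H]2C | target

**Step count and risks**

Total steps: 14. Longest linear sequence: 10 steps (steps 1–4 and 9–14; the linalool branch, steps 5–8 and 9–14, is equally long).

Risk 1, step 13. The cycloaddition may be slower than thermal loss of the dienol silyl group or ionisation of the tertiary allylic silyl ether, because the dienophile is unactivated, 1,1-disubstituted and must form a quaternary centre. The fallback makes the same two bonds stepwise and sets out from 18. Epoxidation with mCPBA should take the electron-rich C9=C20 alkene ahead of the vinyl group and the enone, giving the 9,20-epoxide F1. Cp2TiCl (trivalent titanium, from Cp2TiCl2 and Zn, THF) should open it to the tertiary C9 radical, which closes ring B by 6-exo Giese addition to C10 of the enone (Nugent–RajanBabu-type reductive epoxide cyclisation) to give the cis-fused hydroxymethyl decalone F2. Tosylation (TsCl, pyridine) gives the tosylate F3. KN(SiMe3)2 in THF then closes C3–C20 by intramolecular enolate alkylation, since the C1 enolate could only form a cyclobutane, giving the C13 triethylsilyl ether of the target F4. HF·pyridine returns the route at 21. Its weakness is that the C9 and C10 configurations are no longer enforced by a concerted transition state.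

Risk 2, step 2. The α,β-disubstituted enal may react sluggishly, the silyl enol ether may add to the aldehyde carbonyl instead (Mukaiyama-type 1,2-addition), or facial discrimination may be incomplete. The fallback replaces asymmetric catalysis by resolution and sets out from 2 and 3. A thermal or Me2AlCl-promoted cycloaddition gives 4 together with its enantiomer, the (1S,6S)-aldehyde F1-bis, listed below as F5. Condensation with (1S,2S)-N,N'-dimethyl-1,2-diphenylethane-1,2-diamine gives the diastereomeric aminals, the aminal of 4 F6 and the aminal of the (1S,6S)-aldehyde F7. After chromatographic separation, hydrolysis of F6 on wet silica or in dilute aqueous acetic acid returns the route at 4 and recovers the diamine.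

Risk 3, step 9. Transmetallation of the hindered α-branched alkenylboronate may be slow relative to protodeboronation, and catalyst control at C8 may be eroded by the C4 and C5 centres. The fallback leaves the boron and rhodium manifold: it sets out from 12 and 8, and the alkenylalane 13 from the first half of step 8 is used directly in a copper-catalysed asymmetric conjugate addition ([Cu(MeCN)4]BF4, chiral phosphoramidite ligand, Et2O, −30 °C). Aqueous work-up returns the route at 15; no new compound is formed.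

**Further compounds**

F1 | step 13 | 9,20-epoxide of enone acetate 18 (both C9 epimers) | C=C[C@@](C)(O[Si](CC)(CC)CC)CCC1(CO1)[C@H](C)C[C@@H](OC(C)=O)[C@]2(C)C=CC(=O)C[C@H]2C
F2 | step 13 | cis-fused 2-oxodecalin with C20 hydroxymethyl on C9, C6 acetate and C13 triethylsilyl ether (stereocentres as in the target) | C=C[C@@](C)(O[Si](CC)(CC)CC)CC[C@@]1(CO)[C@@H]2CC(=O)C[C@@H](C)[C@]2(C)[C@H](OC(C)=O)C[C@H]1C
F3 | step 13 | C20 p-toluenesulfonate of F2 | C=C[C@@](C)(O[Si](CC)(CC)CC)CC[C@@]1(COS(=O)(=O)c3ccc(C)cc3)[C@@H]2CC(=O)C[C@@H](C)[C@]2(C)[C@H](OC(C)=O)C[C@H]1C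
F4 | step 13 | C13 triethylsilyl ether of the target | C=C[C@@](C)(O[Si](CC)(CC)CC)CC[C@@]12C[C@H]3C(=O)C[C@@H]1[C@](C)([C@@H]3C)[C@H](OC(C)=O)C[C@H]2C
F5 | step 2 | (1S,6S)-1,6-dimethyl-4-(triisopropylsilyloxy)cyclohex-3-ene-1-carbaldehyde (enantiomer of 4, named F1-bis in the text) | O=C[C@@]1(C)CC=C(O[Si](C(C)C)(C(C)C)C(C)C)C[C@@H]1C
F6 | step 2 | (4S,5S)-2-[(1R,6R)-1,6-dimethyl-4-(triisopropylsilyloxy)cyclohex-3-en-1-yl]-1,3-dimethyl-4,5-diphenylimidazolidine (aminal of 4) | CN1[C@@H](c2ccccc2)[C@H](c2ccccc2)N(C)C1[C@]3(C)CC=C(O[Si](C(C)C)(C(C)C)C(C)C)C[C@H]3C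
F7 | step 2 | (4S,5S)-2-[(1S,6S)-1,6-dimethyl-4-(triisopropylsilyloxy)cyclohex-3-en-1-yl]-1,3-dimethyl-4,5-diphenylimidazolidine (aminal of F5) | CN1[C@@H](c2ccccc2)[C@H](c2ccccc2)N(C)C1[C@@]3(C)CC=C(O[Si](C(C)C)(C(C)C)C(C)C)C[C@@H]3C
F0 | step 9 | none | none
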